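The route rests on cutting ring C where it meets ring A: the ether bond O1–C8a and the acyl bond C4–C4a. These end on adjacent ring-A carbons, and C4a lies next to the oxygen-bearing C5, so ring A can be brought in as a 3,5-dioxygenated aryne that this oxygen polarises. In one operation a primary alkoxide arylates at C8a and the C4a anion so formed acylates on an ester, closing ring C. The precursor is methyl (R)-2-aryl-3-hydroxy-2-(methoxymethoxy)propanoate, holding ring B, C2, the C3 stereocentre and C4; it is deprotonated with hydride before fluoride releases the aryne, so that no O–H remains to quench the aryl anion.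

Key step: step 15

Assumption: the sense of induction of the rhodium–diene catalyst with this ketone cannot be fixed in advance; step 12 is written for the diene antipode that delivers the aryl group to the Si face of the keto group (taken as the (1R,4R) ligand), the mirror-image ligand being used otherwise.
Assumption: methyl glycerate is used as the racemate, since its stereocentre is destroyed in step 5.
Remark: C2 of esters 24–26 and C3 of 30 and 31 are (R); the descriptor does not change in the annulation because the ester carbon becomes the C4 carbonyl with the same rank.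

**Aryne precursor**

Step 1
Reactants: 1 phloroglucinol
Product: 2 3,5-bis(methoxymethoxy)phenol
Conditions: MOMCl (2.0 equiv), i-Pr2NEt, DMF, 0 °C to rt
Reagents that add atoms: chloromethyl methyl ether, COCCl
Why: Williamson-type O-alkylation; the three hydroxyls are equivalent, so two equivalents of the chloride should give the bis-ether as the main component of a statistical mixture, with mono- and tris-ethers separated by chromatography and recycled.

Step 2
Reactants: 2 3,5-bis(methoxymethoxy)phenol
Product: 3 2-bromo-3,5-bis(methoxymethoxy)phenol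
Conditions: NBS (1.0 equiv), CH2Cl2, −78 °C
Reagents that add atoms: N-bromosuccinimide, O=C1CCC(=O)N1Br
Why: Electrophilic aromatic bromination; in a non-polar solvent at low temperature the hydrogen-bonded hydroxyl should steer bromine to the ortho carbon C2 in preference to C4, which is shielded by two flanking OMOM groups.

Step 3
Reactants: 3 2-bromo-3,5-bis(methoxymethoxy)phenol
Product: 7 3,5-bis(methoxymethoxy)-2-(trimethylsilyl)phenyl trifluoromethanesulfonate, via silyl ether 4 (not isolated), via aryllithium 5 (not isolated), via lithium phenoxide 6 (not isolated)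
Conditions: HMDS, THF, 65 °C, then evaporation; n-BuLi, THF, −78 °C; Tf2O, −78 °C
Reagents that add atoms: hexamethyldisilazane, C[Si](C)(C)N[Si](C)(C)C; trifluoromethanesulfonic anhydride, O=S(=O)(OS(=O)(=O)C(F)(F)F)C(F)(F)F
Why: O-silylation, bromine–lithium exchange, retro-Brook rearrangement (anionic 1,3-shift of silicon from oxygen to carbon) and O-triflation of the resulting phenoxide form the established sequence to ortho-silylaryl triflates, the exchange at −78 °C being far faster than any ortho-lithiation next to a MOM ether.

**Keto ester**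

Step 4
Reactants: 8 methyl glycerate
Product: 9 methyl 3-[(tert-butyldimethylsilyl)oxy]-2-hydroxypropanoate
Conditions: TBSCl, imidazole, CH2Cl2, 0 °C
Reagents that add atoms: tert-butyldimethylsilyl chloride, CC(C)(C)[Si](C)(C)Cl
Why: Silylation with a bulky silyl chloride should select the primary over the secondary hydroxyl.

Step 5
Reactants: 9 methyl 3-[(tert-butyldimethylsilyl)oxy]-2-hydroxypropanoate
Product: 10 methyl 3-[(tert-butyldimethylsilyl)oxy]-2-oxopropanoate
Conditions: Dess–Martin periodinane, CH2Cl2, rt
Reagents that add atoms: none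
Why: Dess–Martin oxidation should convert the secondary alcohol into the alpha-keto ester under neutral conditions that leave the silyl ether untouched.

**Ring B and the annulation precursor**

Step 6
Reactants: 11 catechol
Product: 12 1,2-bis(methoxymethoxy)benzene
Conditions: MOMCl, i-Pr2NEt, CH2Cl2, 0 °C to rt
Reagents that add atoms: chloromethyl methyl ether, COCCl
Why: Double Williamson-type O-alkylation of catechol should give the bis-MOM ether, which serves both as protection to the end and as the directing group for two later lithiations.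

Step 7
Reactants: 12 1,2-bis(methoxymethoxy)benzene
Product: 15 2,3-bis(methoxymethoxy)phenol, via aryllithium 13 (not isolated), via lithium borate 14 (not isolated)
Conditions: n-BuLi, TMEDA, THF, 0 °C; B(OMe)3, −78 °C to rt; H2O2 (30% aq.), 0 °C to rt
Reagents that add atoms: hydrogen peroxide, OO
Why: Directed ortho-metalation next to an OMOM group, borylation and oxidative conversion of the C–B into a C–O bond by basic peroxide should give the phenol with its three oxygens already differentiated.

Step 8
Reactants: 15 2,3-bis(methoxymethoxy)phenol; 16 prenyl bromide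
Product: 17 1,2-bis(methoxymethoxy)-3-[(3-methylbut-2-en-1-yl)oxy]benzene
Conditions: K2CO3, acetone, reflux
Reagents that add atoms: none
Why: Williamson ether synthesis; the phenoxide should displace bromide at the primary allylic carbon.

Step 9
Reactants: 17 1,2-bis(methoxymethoxy)-3-[(3-methylbut-2-en-1-yl)oxy]benzene
Product: 19 2,3-bis(methoxymethoxy)-6-(2-methylbut-3-en-2-yl)phenol, via dienone 18 (not isolated)
Conditions: PhNEt2, 190 °C
Reagents that add atoms: none
Why: Aromatic Claisen rearrangement; the [3,3] shift should deliver the allyl unit with inversion of its termini to the only free ortho carbon, and tautomerisation of the dienone in the basic solvent restores the phenol.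

Step 10
Reactants: 19 2,3-bis(methoxymethoxy)-6-(2-methylbut-3-en-2-yl)phenol
Product: 20 2-methoxy-3,4-bis(methoxymethoxy)-1-(2-methylbut-3-en-2-yl)benzene
Conditions: MeI, K2CO3, DMF, 40 °C
Reagents that add atoms: iodomethane, CI
Why: Williamson O-methylation of the hindered phenoxide in a dipolar aprotic solvent should fix the only methyl ether of the target and remove the hydroxyl that could cyclise on to the alkene.

Step 11
Reactants: 20 2-methoxy-3,4-bis(methoxymethoxy)-1-(2-methylbut-3-en-2-yl)benzene
Product: 23 [4-methoxy-2,3-bis(methoxymethoxy)-5-(2-methylbut-3-en-2-yl)phenyl]boronic acid, via aryllithium 21 (not isolated), via lithium borate 22 (not isolated)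
Conditions: n-BuLi, TMEDA, THF, 0 °C; B(OMe)3, −78 °C to rt; aq. NH4Cl
Reagents that add atoms: trimethyl borate, COB(OC)OC; water, O
Why: Directed ortho-metalation should remove the only ring hydrogen next to an OMOM group (the other is flanked by the tert-alkyl group), and borylation with mild hydrolysis gives the boronic acid.

Step 12
Reactants: 23 [4-methoxy-2,3-bis(methoxymethoxy)-5-(2-methylbut-3-en-2-yl)phenyl]boronic acid; 10 methyl 3-[(tert-butyldimethylsilyl)oxy]-2-oxopropanoate
Product: 24 methyl (2R)-3-[(tert-butyldimethylsilyl)oxy]-2-hydroxy-2-[4-methoxy-2,3-bis(methoxymethoxy)-5-(2-methylbut-3-en-2-yl)phenyl]propanoate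
Conditions: [RhCl(C2H4)2]2 (2.5 mol%), (1R,4R)-2,5-diphenylbicyclo[2.2.2]octa-2,5-diene (6 mol%), KOH (aq., 0.3 equiv), 1,4-dioxane, 30 °C
Reagents that add atoms: none
Why: Rhodium-catalysed asymmetric 1,2-addition of an arylboronic acid to an alpha-keto ester; transmetalation gives an aryl–rhodium species in the chiral diene pocket, which should tell the ester from the silyloxymethyl group and deliver the aryl group to the Si face of the ketone, setting the (R) tertiary alcohol without any oxidant that could touch the terminal alkene.

Step 13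
Reactants: 24 methyl (2R)-3-[(tert-butyldimethylsilyl)oxy]-2-hydroxy-2-[4-methoxy-2,3-bis(methoxymethoxy)-5-(2-methylbut-3-en-2-yl)phenyl]propanoate
Product: 25 methyl (2R)-3-[(tert-butyldimethylsilyl)oxy]-2-(methoxymethoxy)-2-[4-methoxy-2,3-bis(methoxymethoxy)-5-(2-methylbut-3-en-2-yl)phenyl]propanoate
Conditions: MOMCl, i-Pr2NEt, NaI, ClCH2CH2Cl, 60 °C
Reagents that add atoms: chloromethyl methyl ether, COCCl
Why: O-alkylation of the hindered tertiary alcohol by the iodomethyl ether formed in situ (Finkelstein activation) should proceed under an amine base too weak to form an alkoxide, so the silyl group cannot migrate.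

Step 14
Reactants: 25 methyl (2R)-3-[(tert-butyldimethylsilyl)oxy]-2-(methoxymethoxy)-2-[4-methoxy-2,3-bis(methoxymethoxy)-5-(2-methylbut-3-en-2-yl)phenyl]propanoate
Product: 26 methyl (2R)-3-hydroxy-2-(methoxymethoxy)-2-[4-methoxy-2,3-bis(methoxymethoxy)-5-(2-methylbut-3-en-2-yl)phenyl]propanoate
Conditions: TBAF, AcOH, THF, 0 °C to rt
Reagents that add atoms: none
Why: Fluoride cleavage of the silyl ether; acetic acid protonates the alkoxide as it forms, so retro-aldol cleavage and ester exchange should not occur.

**Annulation and end game**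

Step 15
Reactants: 26 methyl (2R)-3-hydroxy-2-(methoxymethoxy)-2-[4-methoxy-2,3-bis(methoxymethoxy)-5-(2-methylbut-3-en-2-yl)phenyl]propanoate; 7 3,5-bis(methoxymethoxy)-2-(trimethylsilyl)phenyl trifluoromethanesulfonate
Product: 30 (3R)-3,5,7-tris(methoxymethoxy)-3-[4-methoxy-2,3-bis(methoxymethoxy)-5-(2-methylbut-3-en-2-yl)phenyl]-2,3-dihydro-4H-chromen-4-one, via sodium alkoxide 27 (not isolated), via aryne 28 (not isolated), via aryl anion 29 (not isolated)
Conditions: NaH, THF, 0 °C; then 7 (1.8 equiv), CsF, 18-crown-6, THF, 0 °C to rt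
Reagents that add atoms: none
Why: Proposed new method: hydride turns 26 into alkoxide 27 so that no O–H remains, and fluoride then attacks the aryl silicon of 7 with loss of triflate to release aryne 28 (any alkoxide that desilylates 7 itself is returned from its silyl ether by fluoride). The alkoxide should add to the aryne carbon remote from the flanking OMOM group, which puts the charge of 29 on the carbon next to that oxygen where it is inductively stabilised; this regiochemistry (O1 on C8a, anion on C4a) is the selectivity the step needs and the 3-alkoxy substituent of the aryne secures it. The aryl anion then attacks the methyl ester in a 6-exo-trig closure of ring C and methoxide leaves, so O1–C8a and C4–C4a form in one operation. The closest known reaction types are the fluoride-triggered annulation of ortho-silylaryl triflates with salicylate esters to xanthones and the O–H insertion of arynes into aliphatic alcohols; new here is an aliphatic beta-alkoxide ester as partner. No stereocentre is formed, and C3 is quaternary and cannot enolise, so its configuration should be carried through unchanged. Acyl capture must outrun retro-aldol loss of formaldehyde from 27 and any protonation of 29, which is why the alkoxide is made cold with hydride, no protic species is present and the aryne precursor is used in excess.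

Step 16
Reactants: 30 (3R)-3,5,7-tris(methoxymethoxy)-3-[4-methoxy-2,3-bis(methoxymethoxy)-5-(2-methylbut-3-en-2-yl)phenyl]-2,3-dihydro-4H-chromen-4-one
Product: 31 (3R)-3-[2,3-dihydroxy-4-methoxy-5-(2-methylbut-3-en-2-yl)phenyl]-3,5,7-trihydroxy-2,3-dihydro-4H-chromen-4-one
Conditions: HCl (3 M in MeOH), THF, rt to 40 °C
Reagents that add atoms: none
Why: Acid-catalysed acetal exchange should remove all five MOM groups as dimethoxymethane; the aryl methyl ether survives, the 1,1-dimethylallyl group has no free ortho hydroxyl to cyclise on to, and the mild temperature guards the tertiary benzylic alcohol against dehydration.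

**Compound list**

1 | phloroglucinol (benzene-1,3,5-triol) | Oc1cc(O)cc(O)c1 | starting material
2 | 3,5-bis(methoxymethoxy)phenol | COCOc1cc(O)cc(OCOC)c1 | intermediate
3 | 2-bromo-3,5-bis(methoxymethoxy)phenol | Oc1cc(OCOC)cc(OCOC)c1Br | intermediate
4 | [2-bromo-3,5-bis(methoxymethoxy)phenoxy]trimethylsilane (not isolated) | C[Si](C)(C)Oc1cc(OCOC)cc(OCOC)c1Br | intermediate
5 | [2-lithio-3,5-bis(methoxymethoxy)phenoxy]trimethylsilane (not isolated) | C[Si](C)(C)Oc1cc(OCOC)cc(OCOC)c1[Li] | intermediate
6 | lithium 3,5-bis(methoxymethoxy)-2-(trimethylsilyl)phenoxide (not isolated) | [Li+].[O-]c1cc(OCOC)cc(OCOC)c1[Si](C)(C)C | intermediate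
7 | 3,5-bis(methoxymethoxy)-2-(trimethylsilyl)phenyl trifluoromethanesulfonate | C[Si](C)(C)c1c(OCOC)cc(OCOC)cc1OS(=O)(=O)C(F)(F)F | intermediate
8 | methyl glycerate (methyl 2,3-dihydroxypropanoate, racemic) | COC(=O)C(O)CO | starting material
9 | methyl 3-[(tert-butyldimethylsilyl)oxy]-2-hydroxypropanoate (racemic) | COC(=O)C(O)CO[Si](C)(C)C(C)(C)C | intermediate
10 | methyl 3-[(tert-butyldimethylsilyl)oxy]-2-oxopropanoate | COC(=O)C(=O)CO[Si](C)(C)C(C)(C)C | intermediate
11 | catechol (benzene-1,2-diol) | Oc1ccccc1O | starting material
12 | 1,2-bis(methoxymethoxy)benzene | COCOc1ccccc1OCOC | intermediate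
13 | [2,3-bis(methoxymethoxy)phenyl]lithium (not isolated) | [Li]c1cccc(OCOC)c1OCOC | intermediate
14 | lithium [2,3-bis(methoxymethoxy)phenyl]trimethoxyborate (not isolated) | [Li+].CO[B-](OC)(OC)c1cccc(OCOC)c1OCOC | intermediate
15 | 2,3-bis(methoxymethoxy)phenol | Oc1cccc(OCOC)c1OCOC | intermediate
16 | prenyl bromide (1-bromo-3-methylbut-2-ene) | CC(C)=CCBr | starting material
17 | 1,2-bis(methoxymethoxy)-3-[(3-methylbut-2-en-1-yl)oxy]benzene | CC(C)=CCOc1cccc(OCOC)c1OCOC | intermediate
18 | 2,3-bis(methoxymethoxy)-6-(2-methylbut-3-en-2-yl)cyclohexa-2,4-dien-1-one (not isolated) | C=CC(C)(C)C1C=CC(OCOC)=C(OCOC)C1=O | intermediate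
19 | 2,3-bis(methoxymethoxy)-6-(2-methylbut-3-en-2-yl)phenol | C=CC(C)(C)c1ccc(OCOC)c(OCOC)c1O | intermediate
20 | 2-methoxy-3,4-bis(methoxymethoxy)-1-(2-methylbut-3-en-2-yl)benzene | C=CC(C)(C)c1ccc(OCOC)c(OCOC)c1OC | intermediate
21 | [4-methoxy-2,3-bis(methoxymethoxy)-5-(2-methylbut-3-en-2-yl)phenyl]lithium (not isolated) | C=CC(C)(C)c1cc([Li])c(OCOC)c(OCOC)c1OC | intermediate
22 | lithium trimethoxy[4-methoxy-2,3-bis(methoxymethoxy)-5-(2-methylbut-3-en-2-yl)phenyl]borate (not isolated) | [Li+].CO[B-](OC)(OC)c1cc(C(C)(C)C=C)c(OC)c(OCOC)c1OCOC | intermediate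
23 | [4-methoxy-2,3-bis(methoxymethoxy)-5-(2-methylbut-3-en-2-yl)phenyl]boronic acid | OB(O)c1cc(C(C)(C)C=C)c(OC)c(OCOC)c1OCOC | intermediate
24 | methyl (2R)-3-[(tert-butyldimethylsilyl)oxy]-2-hydroxy-2-[4-methoxy-2,3-bis(methoxymethoxy)-5-(2-methylbut-3-en-2-yl)phenyl]propanoate | COC(=O)[C@](O)(CO[Si](C)(C)C(C)(C)C)c1cc(C(C)(C)C=C)c(OC)c(OCOC)c1OCOC | intermediate
25 | methyl (2R)-3-[(tert-butyldimethylsilyl)oxy]-2-(methoxymethoxy)-2-[4-methoxy-2,3-bis(methoxymethoxy)-5-(2-methylbut-3-en-2-yl)phenyl]propanoate | COC(=O)[C@](OCOC)(CO[Si](C)(C)C(C)(C)C)c1cc(C(C)(C)C=C)c(OC)c(OCOC)c1OCOC | intermediate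
26 | methyl (2R)-3-hydroxy-2-(methoxymethoxy)-2-[4-methoxy-2,3-bis(methoxymethoxy)-5-(2-methylbut-3-en-2-yl)phenyl]propanoate | COC(=O)[C@](OCOC)(CO)c1cc(C(C)(C)C=C)c(OC)c(OCOC)c1OCOC | intermediate
27 | sodium alkoxide of 26 at the primary oxygen, (2R) (not isolated) | [Na+].COC(=O)[C@](OCOC)(C[O-])c1cc(C(C)(C)C=C)c(OC)c(OCOC)c1OCOC | intermediate
28 | 3,5-bis(methoxymethoxy)benzyne (1,2-didehydro-3,5-bis(methoxymethoxy)benzene) (not isolated) | COCOC1=CC(OCOC)=CC#C1 | intermediate
29 | aryl anion from O-arylation of 27: 3,5-bis(methoxymethoxy)phenyl ether of 26 carrying the negative charge on the ring carbon between the ether oxygen and an OMOM group, (2R), sodium salt (not isolated) | [Na+].COC(=O)[C@](OCOC)(COc1cc(OCOC)cc(OCOC)[c-]1)c1cc(C(C)(C)C=C)c(OC)c(OCOC)c1OCOC | intermediate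
30 | (3R)-3,5,7-tris(methoxymethoxy)-3-[4-methoxy-2,3-bis(methoxymethoxy)-5-(2-methylbut-3-en-2-yl)phenyl]-2,3-dihydro-4H-chromen-4-one | C=CC(C)(C)c1cc([C@@]2(OCOC)COc3cc(OCOC)cc(OCOC)c3C2=O)c(OCOC)c(OCOC)c1OC | intermediate
31 | (3R)-3-[2,3-dihydroxy-4-methoxy-5-(2-methylbut-3-en-2-yl)phenyl]-3,5,7-trihydroxy-2,3-dihydro-4H-chromen-4-one | C=CC(C)(C)c1cc([C@@]2(O)COc3cc(O)cc(O)c3C2=O)c(O)c(O)c1OC | target

**Step count**

Total: 16 steps. Longest linear sequence: 11 steps (steps 6–16, catechol to the target); the aryne precursor (steps 1–3) and the keto ester (steps 4–5) are side branches.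

**Steps most likely to fail**

1. Step 15 (proposed new method). The alkoxide may fragment by retro-aldol loss of formaldehyde (which would also erode the configuration if it reverses), or the aryl anion may be protonated before it reaches the ester. The fallback makes the two bonds one at a time by known reactions and never forms a free alkoxide. It sets out from 26 and 7: the neutral alcohol is O-arylated by aryne O–H insertion (KF, 18-crown-6, THF, −20 °C), where the hydroxyl proton deliberately quenches the aryl anion. This should give the open aryl ether, methyl (2R)-3-[3,5-bis(methoxymethoxy)phenoxy]-2-(methoxymethoxy)-2-[4-methoxy-2,3-bis(methoxymethoxy)-5-(2-methylbut-3-en-2-yl)phenyl]propanoate F1. Treatment with LiTMP (lithium 2,2,6,6-tetramethylpiperidide, THF, −78 to 0 °C) should then lithiate the ring carbon between the ether oxygen and an OMOM group; the ester has no alpha hydrogen. The aryllithium attacks the ester (directed ortho-metalation followed by anionic cyclisation), closing ring C and coming back to the route at 30.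

2. Step 12. Aryl transfer from the ortho-substituted, electron-rich boronic acid may be slow and lose out to protodeboronation, and the catalyst may not discriminate well between the two faces of the ketone. The fallback gives up catalysis for resolution and sets out from arene 20. Aryllithium 21 (n-BuLi, TMEDA, THF) is added to keto ester 10 at −78 °C to give racemic methyl 3-[(tert-butyldimethylsilyl)oxy]-2-hydroxy-2-arylpropanoate F2. The conditions of steps 13 and 14 then give the racemic MOM ether F3 and the racemic hydroxy ester F4. Preparative chromatography on a chiral stationary phase separates 26 from its (2S)-enantiomer F5, and the route is rejoined at 26.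

3. Step 9. At the temperature of the rearrangement the allyl group may move on to the para carbon (Cope shift of the dienone), be lost altogether, or the new phenol may close on to its own alkene. The fallback attaches the 1,1-dimethylallyl group by cross-coupling and sets out from phenol 15. Ortho-bromination (NBS, catalytic i-Pr2NH, CH2Cl2, 0 °C) should give 6-bromo-2,3-bis(methoxymethoxy)phenol F6, and methylation (MeI, K2CO3, DMF) gives 1-bromo-2-methoxy-3,4-bis(methoxymethoxy)benzene F7. A branched-selective Suzuki–Miyaura coupling with 3-methylbut-2-enylboronic acid pinacol ester (Pd(OAc)2, a bulky dialkylbiarylphosphine chosen for the gamma isomer, K3PO4, aqueous THF, 40 °C) then joins the aryl carbon to the tertiary allyl terminus and comes back to the route at 20.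

**Further compounds**

F1 | step 15 | methyl (2R)-3-[3,5-bis(methoxymethoxy)phenoxy]-2-(methoxymethoxy)-2-[4-methoxy-2,3-bis(methoxymethoxy)-5-(2-methylbut-3-en-2-yl)phenyl]propanoate | COC(=O)[C@](OCOC)(COc1cc(OCOC)cc(OCOC)c1)c1cc(C(C)(C)C=C)c(OC)c(OCOC)c1OCOC
F2 | step 12 | racemic methyl 3-[(tert-butyldimethylsilyl)oxy]-2-hydroxy-2-[4-methoxy-2,3-bis(methoxymethoxy)-5-(2-methylbut-3-en-2-yl)phenyl]propanoate | COC(=O)C(O)(CO[Si](C)(C)C(C)(C)C)c1cc(C(C)(C)C=C)c(OC)c(OCOC)c1OCOC
F3 | step 12 | racemic methyl 3-[(tert-butyldimethylsilyl)oxy]-2-(methoxymethoxy)-2-[4-methoxy-2,3-bis(methoxymethoxy)-5-(2-methylbut-3-en-2-yl)phenyl]propanoate | COC(=O)C(OCOC)(CO[Si](C)(C)C(C)(C)C)c1cc(C(C)(C)C=C)c(OC)c(OCOC)c1OCOC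
F4 | step 12 | racemic methyl 3-hydroxy-2-(methoxymethoxy)-2-[4-methoxy-2,3-bis(methoxymethoxy)-5-(2-methylbut-3-en-2-yl)phenyl]propanoate | COC(=O)C(OCOC)(CO)c1cc(C(C)(C)C=C)c(OC)c(OCOC)c1OCOC
F5 | step 12 | methyl (2S)-3-hydroxy-2-(methoxymethoxy)-2-[4-methoxy-2,3-bis(methoxymethoxy)-5-(2-methylbut-3-en-2-yl)phenyl]propanoate (unwanted enantiomer, removed) | COC(=O)[C@@](OCOC)(CO)c1cc(C(C)(C)C=C)c(OC)c(OCOC)c1OCOC
F6 | step 9 | 6-bromo-2,3-bis(methoxymethoxy)phenol | Oc1c(Br)ccc(OCOC)c1OCOC
F7 | step 9 | 1-bromo-2-methoxy-3,4-bis(methoxymethoxy)benzene | COc1c(Br)ccc(OCOC)c1OCOC
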